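We charge 0.020 M of substrate and 5.00 mM of other conformer with 1.5 mM of catalyst, and these amounts go in by four different routes:

| setting | amber | grey | green | violet |
|---|---|---|---|---|
| substrate | 0.020 M | 0.020 M | 0.020 M | 0.020 M (fed, over 8.00 h) |
| other conformer | 5.00 mM | 5.00 mM (fed, over 8.00 h) | 5.00 mM | 5.00 mM |
| catalyst | 1.5 mM | 1.5 mM | 1.5 mM | 1.5 mM |
| time | 10 h | 10 h |  | 10 h |
| remark | a closed flask charged with all of it at once and left for 10 h | all but other conformer at the start; other conformer goes in evenly over 8.00 h, the run ends at 10 h | one stirred flow tank at steady state, fed with the mixture as stated, mean residence time 10 h | all but substrate at the start; substrate goes in evenly over 8.00 h, the run ends at 10 h |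

    substrate ⇌ other conformer (K1 = 0.50, k1 = 0.026 /min)
    substrate + catalyst → catalyst + target (k2 = 17 /M/min)
    catalyst + other conformer → catalyst + isomer of the product (k3 = 73 /M/min)
    substrate → uncatalysed product (k4 = 0.0031 /min)

1. the set-up with the highest amount of target at the outlet or at the end, in percent of the substrate and other conformer together put in ("none" if the first two lie within 2 percentage points) (amber / grey / green / violet / none)
2. amount of target at the outlet or at the end, in percent of the substrate and other conformer together put in, amber
3. amount of target at the outlet or at the end, in percent of the substrate and other conformer together put in, grey
4. amount of target at the outlet or at the end, in percent of the substrate and other conformer together put in, green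
5. amount of target at the outlet or at the end, in percent of the substrate and other conformer together put in, violet

- the stated concentrations are those of everything mixed, before any reaction; amounts are the same in each set-up
- the feed brings no volume worth counting
- run time (amber): 10 h

Turn the question round: for one set-up to win clearly, the way of feeding would have to matter. Each step takes one organic molecule and catalyst comes back, so with catalyst held a molecule's fate does not hang on its neighbours. Our zero is therefore a finished flask, where feeding order shifts the yield by nothing. A batch set-up can leave that zero by leaving unreacted charge, and a clear winner would need the runner-up to end 2 percentage points of target short.

Substrate goes to target at 0.0255 /min. Other conformer goes to isomer of the product at 0.109 /min and returns at 0.0520 /min, so its return chance r is 32.2%. Substrate's net exit rate k_n, counting those returns, is 0.0462 /min. The target chance p, the fraction of substrate ending as target (its selectivity), is the target rate over k_n: 55.2%. Other conformer's chance is r times p, 17.8%.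

Weighting by the charges gives 47.7% for amber, 47.7% for grey and 47.7% for violet. Violet's feed stops with 120 min to run, against a life 1/k_n of 21.6 min. We reckon its hold-up, near 1/(k_n t) of the substrate fed over time t, at about 0.0176% of that charge by the end.

In green the outlet is one more exit, at 0.00167 /min. That lowers r to 31.9% and p to 53.1%, so green gives 45.9%. We expect a tie at the top.

The forecast gave 47.7% for amber, 47.7% for grey, 47.7% for violet, 45.9% for green and none as best, with “all three batch-type runs essentially complete with the same yield whatever the feeding schedule”.

The simulation gives 47.7% for amber, 47.7% for grey, 47.7% for violet and 45.9% for green, so best is none. Amber's target stands at 47.7% mainly because of the step to isomer of the product: with that step struck out, amber gives 89.2% against 47.7%. More catalyst speeds the target step and the step to isomer of the product, while substrate's turning into other conformer stays at 0.026 /min. At 0.0037 M of catalyst, substrate's p becomes 71.6%, and that neighbour of amber ends with 59.6% of target, counted on substrate and other conformer together.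

The constants are those of an exercise.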